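Ring A of the flavone is cut at two adjacent bonds, C8a–O1 and C4a–C4. These ortho positions are flanked by the oxygenated carbons C8 and C5; with both written as methyl ethers, the aryne spanning C4a and C8a, 3,4,5,6-tetramethoxybenzyne, is mirror-symmetric. Insertion of this aryne into the C–O bond of an α-methoxycinnamic acid therefore forms both bonds in one operation, with no regiochemical question, and gives a 2'-hydroxychalcone holding all carbons of the target. The aryne precursor is the ortho-silyl aryl triflate 9, the partner the Z acid 13. Oxidative closure of ring C and chelation-guided cleavage of the C5 methyl ether finish the synthesis.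

Key step: step 6

Remark: flavone numbering is used for the target (ring A = benzo ring C4a–C8a, ring C = pyranone, ring B = 3-methoxyphenyl). The Z geometry of 13 and 15 is taken as the thermodynamically preferred outcome of the condensation; it is erased in step 7, so an E/Z mixture would serve equally. Compounds 1, 10 and 11 are taken as commercial.

**Step 1**
Reactants: 1 1,2,3,4-tetramethoxybenzene
Product: 4 2,3,4,5-tetramethoxyphenol, via aryllithium 2 (not isolated), via lithium aryltrimethoxyborate 3 (not isolated)
Conditions: n-BuLi, TMEDA, THF, 0 °C; B(OMe)3, −78 °C → rt; AcOH, 30% H2O2, 0 °C → rt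
Reagents that add atoms: hydrogen peroxide, OO
Why: Directed ortho-metalation by a flanking methoxy group at one of the two equivalent ring C–H positions, then borylation and boronate oxidation with 1,2-shift of the aryl group from boron to oxygen, should place the hydroxyl exactly where lithium stood.

**Step 2**
Reactants: 4 2,3,4,5-tetramethoxyphenol
Product: 5 2-bromo-3,4,5,6-tetramethoxyphenol
Conditions: NBS, MeCN, −20 °C → 0 °C
Reagents that add atoms: N-bromosuccinimide, O=C1CCC(=O)N1Br
Why: Electrophilic aromatic bromination can only occur at the single free ring position, which is ortho to the hydroxyl and para to a methoxy group, and low temperature under anhydrous conditions should suppress oxidation of the electron-rich phenol.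

**Step 3**
Reactants: 5 2-bromo-3,4,5,6-tetramethoxyphenol
Product: 6 (2-bromo-3,4,5,6-tetramethoxyphenoxy)trimethylsilane
Conditions: HMDS, THF, 70 °C; evaporate
Reagents that add atoms: hexamethyldisilazane, C[Si](C)(C)N[Si](C)(C)C
Why: O-Silylation of the phenol with HMDS gives only ammonia as by-product, so the crude silyl ether can be used after removal of volatiles.

**Step 4**
Reactants: 6 (2-bromo-3,4,5,6-tetramethoxyphenoxy)trimethylsilane
Product: 9 3,4,5,6-tetramethoxy-2-(trimethylsilyl)phenyl trifluoromethanesulfonate, via aryllithium 7 (not isolated), via lithium 2-silylphenoxide 8 (not isolated)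
Conditions: n-BuLi, THF, −100 °C → −80 °C; Tf2O, −100 °C → rt
Reagents that add atoms: trifluoromethanesulfonic anhydride, O=S(=O)(OS(=O)(=O)C(F)(F)F)C(F)(F)F
Why: Bromine–lithium exchange is followed by a 1,3 O-to-C silyl shift (retro-Brook rearrangement) driven by formation of the lithium phenoxide, which Tf2O then sulfonylates on oxygen, the standard sequence from ortho-bromophenols to ortho-silyl aryl triflates.

**Step 5**
Reactants: 10 3-methoxybenzaldehyde; 11 methyl methoxyacetate
Product: 13 (Z)-2-methoxy-3-(3-methoxyphenyl)acrylic acid, via methyl ester 12 (not isolated)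
Conditions: NaOMe, MeOH, 0 °C → 65 °C; then 2 M aq. NaOH, 65 °C; then 1 M HCl, 0 °C
Reagents that add atoms: sodium hydroxide, [Na+].[OH-]
Why: Claisen-type aldol condensation of the ester enolate with the non-enolisable aldehyde and E1cB loss of water should give the thermodynamically favoured Z enol ether (aryl trans to the carboxyl group), and saponification in the same flask with cold acidification should leave the enol ether intact.

**Step 6**
Reactants: 9 3,4,5,6-tetramethoxy-2-(trimethylsilyl)phenyl trifluoromethanesulfonate; 13 (Z)-2-methoxy-3-(3-methoxyphenyl)acrylic acid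
Product: 15 (Z)-1-(2-hydroxy-3,4,5,6-tetramethoxyphenyl)-2-methoxy-3-(3-methoxyphenyl)prop-2-en-1-one, via 3,4,5,6-tetramethoxybenzyne 14 (not isolated)
Conditions: CsF, THF, 125 °C, sealed tube
Reagents that add atoms: none
Why: Fluoride attacks silicon and triflate leaves, releasing aryne 14; the caesium carboxylate of 13 adds through oxygen to one aryne carbon, and the ortho-aryl anion so formed attacks the neighbouring ester carbonyl to give a four-membered alkoxide that opens with O-to-C acyl transfer to the phenoxide ketone, so that the future C8a–O1 and C4a–C4 bonds arise together. The closest known reaction type is the fluoride-induced insertion of arynes into the C–O bond of carboxylic acids, which gives ortho-hydroxyaryl ketones. No ring is closed and no stereocentre is formed; the Z enol ether of 13 should be carried over unchanged because the alkene takes no part. Regioselectivity is not at stake, since 14 has a mirror plane through the triple bond and both aryne carbons carry an ortho methoxy group. The step needs O-attack of the carboxylate ahead of any reaction at the electron-poor enol ether alkene, and acyl transfer ahead of protonation of the aryl anion. The first is secured by the far higher nucleophilicity of the carboxylate, the second by working hot in THF with excess CsF and no other proton source.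

**Step 7**
Reactants: 15 (Z)-1-(2-hydroxy-3,4,5,6-tetramethoxyphenyl)-2-methoxy-3-(3-methoxyphenyl)prop-2-en-1-one
Product: 16 3,5,6,7,8-pentamethoxy-2-(3-methoxyphenyl)-4H-chromen-4-one
Conditions: I2 (cat.), DMSO, 120 °C
Reagents that add atoms: none
Why: Iodine/DMSO oxidative cyclisation of a 2'-hydroxychalcone, by 6-endo conjugate addition of the phenol oxygen to Cβ and iodine-mediated dehydrogenation of the new ring with DMSO reoxidising HI, should give the 3-methoxyflavone with the α-methoxy group at C3 and the alkene geometry no longer relevant.

**Step 8**
Reactants: 16 3,5,6,7,8-pentamethoxy-2-(3-methoxyphenyl)-4H-chromen-4-one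
Product: 18 Emmaosunin (5-hydroxy-3,6,7,8-tetramethoxy-2-(3-methoxyphenyl)-4H-chromen-4-one), via dichloroboron chelate 17 (not isolated)
Conditions: BCl3, CH2Cl2, −78 °C → 0 °C; then H2O
Reagents that add atoms: none
Why: In this chelation-directed Lewis-acid ether cleavage BCl3 bridges the C4 carbonyl oxygen and the peri C5 methoxy oxygen in a six-membered chelate and chloride removes that methyl group, while the C3 methoxy group (only a strained five-membered chelate possible) and the other aryl methyl ethers should survive at low temperature with a small excess of reagent.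

**Compound list**

1 | 1,2,3,4-tetramethoxybenzene | COc1ccc(OC)c(OC)c1OC | starting material
2 | (2,3,4,5-tetramethoxyphenyl)lithium | COc1cc([Li])c(OC)c(OC)c1OC | intermediate
3 | lithium trimethoxy(2,3,4,5-tetramethoxyphenyl)borate | [Li+].CO[B-](OC)(OC)c1cc(OC)c(OC)c(OC)c1OC | intermediate
4 | 2,3,4,5-tetramethoxyphenol | COc1cc(O)c(OC)c(OC)c1OC | intermediate
5 | 2-bromo-3,4,5,6-tetramethoxyphenol | COc1c(Br)c(O)c(OC)c(OC)c1OC | intermediate
6 | (2-bromo-3,4,5,6-tetramethoxyphenoxy)trimethylsilane | COc1c(Br)c(O[Si](C)(C)C)c(OC)c(OC)c1OC | intermediate
7 | [3,4,5,6-tetramethoxy-2-(trimethylsilyloxy)phenyl]lithium | COc1c([Li])c(O[Si](C)(C)C)c(OC)c(OC)c1OC | intermediate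
8 | lithium 3,4,5,6-tetramethoxy-2-(trimethylsilyl)phenoxide | COc1c([Si](C)(C)C)c([O-])c(OC)c(OC)c1OC.[Li+] | intermediate
9 | 3,4,5,6-tetramethoxy-2-(trimethylsilyl)phenyl trifluoromethanesulfonate | COc1c([Si](C)(C)C)c(OS(=O)(=O)C(F)(F)F)c(OC)c(OC)c1OC | intermediate
10 | 3-methoxybenzaldehyde | COc1cccc(C=O)c1 | starting material
11 | methyl methoxyacetate | COCC(=O)OC | starting material
12 | methyl (Z)-2-methoxy-3-(3-methoxyphenyl)acrylate | COc1cccc(/C=C(\OC)C(=O)OC)c1 | intermediate
13 | (Z)-2-methoxy-3-(3-methoxyphenyl)acrylic acid | COc1cccc(/C=C(\OC)C(=O)O)c1 | intermediate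
14 | 3,4,5,6-tetramethoxybenzyne | COC1=C(OC)C(OC)=C(OC)C#C1 | intermediate
15 | (Z)-1-(2-hydroxy-3,4,5,6-tetramethoxyphenyl)-2-methoxy-3-(3-methoxyphenyl)prop-2-en-1-one | COc1cccc(/C=C(\OC)C(=O)c2c(O)c(OC)c(OC)c(OC)c2OC)c1 | intermediate
16 | 3,5,6,7,8-pentamethoxy-2-(3-methoxyphenyl)-4H-chromen-4-one | COc1cccc(-c2oc3c(OC)c(OC)c(OC)c(OC)c3c(=O)c2OC)c1 | intermediate
17 | dichloro{[3,6,7,8-tetramethoxy-2-(3-methoxyphenyl)-4-oxo-4H-chromen-5-yl]oxy}borane (boron chelated by the C4 carbonyl) | COc1cccc(-c2oc3c(OC)c(OC)c(OC)c(OB(Cl)Cl)c3c(=O)c2OC)c1 | intermediate
18 | Emmaosunin, 5-hydroxy-3,6,7,8-tetramethoxy-2-(3-methoxyphenyl)-4H-chromen-4-one | COc1cccc(-c2oc3c(OC)c(OC)c(OC)c(O)c3c(=O)c2OC)c1 | target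

Total step count: 8. Longest linear sequence: 7 steps (steps 1, 2, 3, 4, 6, 7, 8); step 5 is a one-step branch.

**Steps most likely to fail**

Step 6. Three processes threaten it: protonation of the ortho-aryl anion before it reaches the ester carbonyl, which would stop the sequence at the aryl ester; a second arylation of the product phenoxide by further aryne; and thermal conjugate closure of the phenoxide onto the enone at 125 °C. The last would do little harm, because ring-closed material should be dehydrogenated to 16 under the conditions of step 7. The fallback sets out from 5 and 13 and comes back at 15. Esterification of bromophenol 5 with acid 13 (DCC, DMAP, CH2Cl2) would give 2-bromo-3,4,5,6-tetramethoxyphenyl (Z)-2-methoxy-3-(3-methoxyphenyl)acrylate F1. Treatment with n-BuLi in THF at −100 °C should effect bromine–lithium exchange, and the ortho-lithiated aryl ester should undergo the 1,3 O-to-C acyl shift (anionic Fries-type rearrangement triggered by halogen–metal exchange) to give 15 after protonation. This generates the same ortho-acyloxy aryl anion without an aryne, without a proton source and at a temperature where conjugate closure cannot follow.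

Step 8. Site selectivity may be lost: the C3 methoxy group also neighbours the carbonyl, and the C6 methoxy group neighbours the new boron phenoxide, so either may be cleaved along with the C5 group. The fallback sets out from 16 and comes back at 18. AlBr3 in MeCN would be allowed to remove both carbonyl-flanking methyl groups, giving 3,5-dihydroxy-6,7,8-trimethoxy-2-(3-methoxyphenyl)-4H-chromen-4-one F3. The C3 hydroxyl is the more acidic and is not locked in the strong six-membered hydrogen bond to C4=O, so it should be methylated alone with MeI (1 equiv) and K2CO3 in acetone, giving 18. Site-selective cleavage is thus replaced by site-selective alkylation.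

Step 7. Iodine or HI may add across the electron-rich enol ether, the enol methyl group may be lost under the acidic conditions, or closure may occur at Cα in a 5-exo sense instead of clean dehydrogenative 6-endo closure. The fallback sets out from 15 and comes back at 16. Base-mediated oxa-Michael closure (NaOAc, EtOH, reflux) would give trans-3,5,6,7,8-pentamethoxy-2-(3-methoxyphenyl)chroman-4-one F2 (racemic), which would then be dehydrogenated with DDQ in dioxane at reflux to 16. Ring closure and oxidation are thereby separated and no iodine or HI is present.

**Further compounds**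

F1 | step 6 | 2-bromo-3,4,5,6-tetramethoxyphenyl (Z)-2-methoxy-3-(3-methoxyphenyl)acrylate | COc1cccc(/C=C(\OC)C(=O)Oc2c(Br)c(OC)c(OC)c(OC)c2OC)c1
F2 | step 7 | trans-3,5,6,7,8-pentamethoxy-2-(3-methoxyphenyl)chroman-4-one (racemic, one enantiomer drawn) | COc1cccc([C@@H]2[C@H](C(=O)c3c(OC)c(OC)c(OC)c(OC)c3O2)OC)c1
F3 | step 8 | 3,5-dihydroxy-6,7,8-trimethoxy-2-(3-methoxyphenyl)-4H-chromen-4-one | COc1cccc(-c2oc3c(OC)c(OC)c(OC)c(O)c3c(=O)c2O)c1
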